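**Retrosynthetic overview**

1. The angelate is cut to angelic acid and the (S)-benzylic alcohol. The carbinol comes from the C5 aryl methyl ketone by Corey–Bakshi–Shibata reduction, and the ketone from a C5 bromide by Stille coupling with a 1-ethoxyvinyl stannane.
2. The C2 acrylate C(=CH2)CO2Me comes from methoxycarbonylation of a 1-(triflyloxy)vinyl group, made by kinetic enol triflation of a C2 acetyl group. The C3 silyl ether is exchanged for the acetate before the ester exists.
3. Feature: in the 2,3-dihydrobenzofuran, C3 is a benzylic carbinol carbon and the adjacent C2 (bonded to O1) carries the acrylate carbon. With that carbon as a ketone C=O, C2–C3 is the aldol bond of a β-hydroxy ketone inside the five-membered ring.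
4. Retro-aldol across C2–C3 gives 5-bromo-2-(2-oxopropoxy)benzaldehyde, made from 5-bromosalicylaldehyde and chloroacetone.
5. Ring order: the benzene ring is bought. The dihydrofuran ring is the only ring made, and it closes in the aldol step together with both ring stereocentres.

Key step: step 2

Assumption: the sense of induction is taken from the accepted transition state of proline aldol reactions (E-enamine anti to the carboxyl group, aldehyde bound by the acid), on which D-proline should give the (2R,3S) aldol; if the opposite sense were found, L-proline would be used and nothing else would change.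

**Route**

Step 1
Reactants: 1 5-bromosalicylaldehyde; 2 chloroacetone
Product: 3 5-bromo-2-(2-oxopropoxy)benzaldehyde
Conditions: K2CO3, KI (10 mol %), acetone, 20 °C
Reagents that add atoms: none
Why: Williamson ether synthesis of the phenoxide with chloroacetone (iodide-assisted); the mild carbonate base at room temperature should leave the keto aldehyde uncyclised and not take it on to the 2-acetylbenzofuran of the Rap–Stoermer reaction.

Step 2
Reactants: 3 5-bromo-2-(2-oxopropoxy)benzaldehyde
Product: 4 1-[(2R,3S)-5-bromo-3-hydroxy-2,3-dihydro-1-benzofuran-2-yl]ethan-1-one (cis)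
Conditions: D-proline (30 mol %), DMF, 4 °C; cold aqueous work-up, crude product used at once
Reagents that add atoms: none
Why: D-Proline condenses with the ketone to the E-enamine on the aryloxy-bearing methylene, whose carbon adds to the ortho aldehyde while the carboxylic acid hydrogen-bonds to the aldehyde oxygen, and hydrolysis of the iminium releases the aldol and the catalyst. The closest known reaction type is the proline-catalysed intramolecular enolexo aldol of ortho-acylaryl ethers of hydroxyacetone, which gives cis-2-acyl-3-hydroxy-2,3-dihydrobenzofurans. The dihydrofuran ring closes in the 5-(enolexo)-exo-trig mode. C2 is set by the catalyst, because the acid delivers the aldehyde to one face of the enamine (the face that gives 2S with L-proline in ketone donors, hence 2R with D-proline), and C3 is set relative to C2 because the three-atom aryl ether tether and the hydrogen bond hold the forming hydroxyl and the iminium carbon on the same face, hence cis and 3S. The step needs the methylene enamine to react and not the methyl enamine, which the ring size secures (five-membered against seven-membered closure), and it needs the aldol to survive, which the non-enolisable aldehyde, the low temperature and the immediate silylation of step 3 secure against loss of water to the 2-acetylbenzofuran.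

Step 3
Reactants: 4 1-[(2R,3S)-5-bromo-3-hydroxy-2,3-dihydro-1-benzofuran-2-yl]ethan-1-one
Product: 5 1-[(2R,3S)-5-bromo-3-{[tert-butyl(dimethyl)silyl]oxy}-2,3-dihydro-1-benzofuran-2-yl]ethan-1-one
Conditions: TBSOTf, 2,6-lutidine, CH2Cl2, −78 °C
Reagents that add atoms: tert-butyldimethylsilyl trifluoromethanesulfonate, CC(C)(C)[Si](C)(C)OS(=O)(=O)C(F)(F)F
Why: Silylation of the secondary alcohol with a silyl triflate and a hindered pyridine base at −78 °C is faster than enolisation, so the β-hydroxy ketone is capped before it can lose water or epimerise at C2, and no stereocentre is touched.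

Step 4
Reactants: 5 1-[(2R,3S)-5-bromo-3-{[tert-butyl(dimethyl)silyl]oxy}-2,3-dihydro-1-benzofuran-2-yl]ethan-1-one
Product: 7 1-[(2R,3S)-5-bromo-3-{[tert-butyl(dimethyl)silyl]oxy}-2,3-dihydro-1-benzofuran-2-yl]ethenyl trifluoromethanesulfonate, via potassium enolate 6 (not isolated)
Conditions: KN(SiMe3)2, THF, −78 °C (ketone added to the base); then N-(5-chloropyridin-2-yl)triflimide, −78 °C
Reagents that add atoms: N-(5-chloropyridin-2-yl)-1,1,1-trifluoro-N-[(trifluoromethyl)sulfonyl]methanesulfonamide, FC(F)(F)S(=O)(=O)N(c1ccc(Cl)cn1)S(=O)(=O)C(F)(F)F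
Why: Kinetic enolate formation and O-triflation (enol triflate synthesis): the bulky amide base at −78 °C should take a proton from the unhindered methyl group and not from the oxygen-bearing ring methine C2–H, and the reactive pyridyl triflimide traps the enolate at −78 °C before it can equilibrate, so C2 keeps its configuration and the β-silyloxy group is not eliminated.

Step 5
Reactants: 7 1-[(2R,3S)-5-bromo-3-{[tert-butyl(dimethyl)silyl]oxy}-2,3-dihydro-1-benzofuran-2-yl]ethenyl trifluoromethanesulfonate
Product: 8 1-[(2R,3S)-5-bromo-3-hydroxy-2,3-dihydro-1-benzofuran-2-yl]ethenyl trifluoromethanesulfonate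
Conditions: HF·pyridine, pyridine, THF, 0 to 20 °C
Reagents that add atoms: none
Why: Fluoride-mediated desilylation under buffered, weakly acidic conditions that the enol triflate and the aryl bromide tolerate; the exchange is placed before the ester is made because a free C3 hydroxyl cis to a C2 acrylate ester would be set up to close to a cis-fused α-methylene-γ-butyrolactone.

Step 6
Reactants: 8 1-[(2R,3S)-5-bromo-3-hydroxy-2,3-dihydro-1-benzofuran-2-yl]ethenyl trifluoromethanesulfonate
Product: 9 (2R,3S)-5-bromo-2-{1-[(trifluoromethanesulfonyl)oxy]ethenyl}-2,3-dihydro-1-benzofuran-3-yl acetate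
Conditions: Ac2O, pyridine, DMAP (cat.), CH2Cl2, 0 °C
Reagents that add atoms: acetic anhydride, CC(=O)OC(C)=O
Why: DMAP-catalysed O-acetylation takes place at oxygen with retention at C3, and because no enolisable ketone remains next to C2 the acetate is no longer exposed to base-induced β-elimination.

Step 7
Reactants: 9 (2R,3S)-5-bromo-2-{1-[(trifluoromethanesulfonyl)oxy]ethenyl}-2,3-dihydro-1-benzofuran-3-yl acetate
Product: 10 methyl 2-[(2S,3S)-3-acetoxy-5-bromo-2,3-dihydro-1-benzofuran-2-yl]prop-2-enoate
Conditions: Pd(OAc)2 (5 mol %), PPh3 (10 mol %), CO (1 atm), MeOH, Et3N, DMF, 20 °C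
Reagents that add atoms: carbon monoxide, [C-]#[O+]; methanol, CO
Why: Palladium-catalysed alkoxycarbonylation of an enol triflate: zerovalent palladium inserts into the C–OTf bond at room temperature, CO insertion and methanolysis give the 2-substituted acrylate, and the electron-rich aryl bromide does not add to the PPh3 catalyst at this temperature (the C2 descriptor changes from R to S only through the priority rules).

Step 8
Reactants: 10 methyl 2-[(2S,3S)-3-acetoxy-5-bromo-2,3-dihydro-1-benzofuran-2-yl]prop-2-enoate; 11 tributyl(1-ethoxyethenyl)stannane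
Product: 13 methyl 2-[(2S,3S)-3-acetoxy-5-acetyl-2,3-dihydro-1-benzofuran-2-yl]prop-2-enoate, via aryl enol ether 12 (not isolated)
Conditions: PdCl2(PPh3)2 (5 mol %), toluene, 90 °C; then 1 M aq. HCl, THF, 0 °C
Reagents that add atoms: water, O
Why: Stille coupling of the aryl bromide with the 1-ethoxyvinyl stannane as an acetyl equivalent, then acid hydrolysis of the enol ether to the methyl ketone; no base or fluoride is added, which spares the C3 acetate (anti to H2) from elimination to the benzofuran, and the hindered ring-bound allylic aryl ether at C2 should ionise far more slowly than the aryl bromide adds to palladium.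

Step 9
Reactants: 13 methyl 2-[(2S,3S)-3-acetoxy-5-acetyl-2,3-dihydro-1-benzofuran-2-yl]prop-2-enoate
Product: 14 methyl 2-[(2S,3S)-3-acetoxy-5-[(1S)-1-hydroxyethyl]-2,3-dihydro-1-benzofuran-2-yl]prop-2-enoate
Conditions: (R)-1-methyl-3,3-diphenyltetrahydro-1H,3H-pyrrolo[1,2-c][1,3,2]oxazaborole (15 mol %), BH3·SMe2, THF, −20 °C (slow addition of 13); then MeOH
Reagents that add atoms: none
Why: Corey–Bakshi–Shibata reduction: the (R)-oxazaborolidine binds borane and the ketone so that hydride reaches the face of the aryl methyl ketone that gives the (S)-carbinol (aryl as the large group), under reagent control remote from the ring stereocentres, while the esters and the acrylate are not reduced by borane at −20 °C.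

Step 10
Reactants: 14 methyl 2-[(2S,3S)-3-acetoxy-5-[(1S)-1-hydroxyethyl]-2,3-dihydro-1-benzofuran-2-yl]prop-2-enoate; 15 angelic acid
Product: 17 methyl 2-[(2S,3S)-3-acetoxy-5-{(1S)-1-[(2Z)-2-methylbut-2-enoyloxy]ethyl}-2,3-dihydro-1-benzofuran-2-yl]prop-2-enoate (target), via mixed anhydride 16 (not isolated)
Conditions: 15, 2,4,6-trichlorobenzoyl chloride, Et3N, toluene, 20 °C; then 14, 70 °C
Reagents that add atoms: none
Why: Yamaguchi esterification: the alcohol attacks the unhindered angeloyl carbonyl of the mixed anhydride, the carbinol C–O bond is not broken so the (S) configuration is retained, and activation without an acyl chloride or a nucleophilic catalyst should avoid Z to E isomerisation to the tiglate.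

**Compound list**

1 | 5-bromosalicylaldehyde (5-bromo-2-hydroxybenzaldehyde) | O=Cc1cc(Br)ccc1O | starting material
2 | chloroacetone (1-chloropropan-2-one) | CC(=O)CCl | starting material
3 | 5-bromo-2-(2-oxopropoxy)benzaldehyde | CC(=O)COc1ccc(Br)cc1C=O | intermediate
4 | 1-[(2R,3S)-5-bromo-3-hydroxy-2,3-dihydro-1-benzofuran-2-yl]ethan-1-one (cis) | CC(=O)[C@@H]1Oc2ccc(Br)cc2[C@@H]1O | intermediate
5 | 1-[(2R,3S)-5-bromo-3-{[tert-butyl(dimethyl)silyl]oxy}-2,3-dihydro-1-benzofuran-2-yl]ethan-1-one | CC(=O)[C@@H]1Oc2ccc(Br)cc2[C@@H]1O[Si](C)(C)C(C)(C)C | intermediate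
6 | potassium 1-[(2R,3S)-5-bromo-3-{[tert-butyl(dimethyl)silyl]oxy}-2,3-dihydro-1-benzofuran-2-yl]ethen-1-olate (methyl-side enolate of 5) | [K+].[O-]C(=C)[C@@H]1Oc2ccc(Br)cc2[C@@H]1O[Si](C)(C)C(C)(C)C | intermediate (not isolated)
7 | 1-[(2R,3S)-5-bromo-3-{[tert-butyl(dimethyl)silyl]oxy}-2,3-dihydro-1-benzofuran-2-yl]ethenyl trifluoromethanesulfonate | C=C(OS(=O)(=O)C(F)(F)F)[C@@H]1Oc2ccc(Br)cc2[C@@H]1O[Si](C)(C)C(C)(C)C | intermediate
8 | 1-[(2R,3S)-5-bromo-3-hydroxy-2,3-dihydro-1-benzofuran-2-yl]ethenyl trifluoromethanesulfonate | C=C(OS(=O)(=O)C(F)(F)F)[C@@H]1Oc2ccc(Br)cc2[C@@H]1O | intermediate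
9 | (2R,3S)-5-bromo-2-{1-[(trifluoromethanesulfonyl)oxy]ethenyl}-2,3-dihydro-1-benzofuran-3-yl acetate | C=C(OS(=O)(=O)C(F)(F)F)[C@@H]1Oc2ccc(Br)cc2[C@@H]1OC(C)=O | intermediate
10 | methyl 2-[(2S,3S)-3-acetoxy-5-bromo-2,3-dihydro-1-benzofuran-2-yl]prop-2-enoate | C=C(C(=O)OC)[C@@H]1Oc2ccc(Br)cc2[C@@H]1OC(C)=O | intermediate
11 | tributyl(1-ethoxyethenyl)stannane | CCCC[Sn](CCCC)(CCCC)C(=C)OCC | starting material
12 | methyl 2-[(2S,3S)-3-acetoxy-5-(1-ethoxyethenyl)-2,3-dihydro-1-benzofuran-2-yl]prop-2-enoate | C=C(C(=O)OC)[C@@H]1Oc2ccc(C(=C)OCC)cc2[C@@H]1OC(C)=O | intermediate (not isolated)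
13 | methyl 2-[(2S,3S)-3-acetoxy-5-acetyl-2,3-dihydro-1-benzofuran-2-yl]prop-2-enoate | C=C(C(=O)OC)[C@@H]1Oc2ccc(C(C)=O)cc2[C@@H]1OC(C)=O | intermediate
14 | methyl 2-[(2S,3S)-3-acetoxy-5-[(1S)-1-hydroxyethyl]-2,3-dihydro-1-benzofuran-2-yl]prop-2-enoate | C=C(C(=O)OC)[C@@H]1Oc2ccc([C@H](C)O)cc2[C@@H]1OC(C)=O | intermediate
15 | angelic acid ((2Z)-2-methylbut-2-enoic acid) | C/C=C(/C)C(=O)O | starting material
16 | (2Z)-2-methylbut-2-enoic 2,4,6-trichlorobenzoic anhydride | C/C=C(/C)C(=O)OC(=O)c1c(Cl)cc(Cl)cc1Cl | intermediate (not isolated)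
17 | methyl 2-[(2S,3S)-3-acetoxy-5-{(1S)-1-[(2Z)-2-methylbut-2-enoyloxy]ethyl}-2,3-dihydro-1-benzofuran-2-yl]prop-2-enoate | C=C(C(=O)OC)[C@@H]1Oc2ccc([C@H](C)OC(=O)/C(C)=C\C)cc2[C@@H]1OC(C)=O | target

**Step count**

Total steps: 10. Longest linear sequence: 10 steps, from 5-bromosalicylaldehyde 1 to target 17.

**Steps most likely to fail**

Step 2. What may go wrong is incomplete enantiofacial discrimination in the ring closure, because the short tether makes the aldehyde react through the face that is the minor one in intermolecular proline aldols; some loss of water to the aromatic benzofuran may add to this. The fallback secures the absolute configuration by resolution and not by the catalyst alone. It sets out from alcohol 8 of insufficient enantiomeric purity, reached through the unchanged steps 3 to 5 (if need be from an aldol run with racemic proline). In place of step 6, 8 is acetylated with vinyl acetate and an immobilised lipase (Candida antarctica lipase B or Burkholderia cepacia lipase, tert-butyl methyl ether, 30 °C). By analogy with 1-indanol-type benzylic alcohols the (3S) enantiomer should be acetylated faster, so that acetate 9 is formed and the unreacted (2S,3R) enol triflate alcohol F1 is left behind and separated. The route is rejoined at 9.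

Step 4. What may go wrong is loss of regiocontrol in the enolisation, by deprotonation at C2 or equilibration of the methyl enolate, which would epimerise C2 or eliminate silanolate to the benzofuran. The fallback avoids any enolate and sets out from ketone 5. Tebbe methylenation (Cp2Ti(μ-CH2)(μ-Cl)AlMe2, pyridine, THF, −40 to 20 °C) should give the isopropenyl silyl ether F2. Bu4NF in THF then gives the isopropenyl alcohol F3, and Ac2O, pyridine and DMAP give the isopropenyl acetate F4. Allylic oxidation of the methyl group with SeO2 (1,4-dioxane, 80 °C) should give the 2-substituted acrolein F5. Pinnick oxidation (NaClO2, NaH2PO4, 2-methylbut-2-ene, t-BuOH, water) gives the acrylic acid F6. Methylation with trimethylsilyldiazomethane in toluene and MeOH returns to the route at bromo acrylate 10.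

Step 10. What may go wrong is isomerisation of the angeloyl group to the tigloyl (E) group during activation or acylation, or ionisation of the electron-rich benzylic alcohol with loss of configuration. The fallback builds the Z double bond on the ester and sets out from alcohol 14. Acylation with 2-[bis(2,2,2-trifluoroethoxy)phosphoryl]propanoic acid (EDC·HCl, DMAP, CH2Cl2, 0 °C) gives the phosphonopropionate ester F7. Still–Gennari olefination with acetaldehyde (KN(SiMe3)2, 18-crown-6, THF, −78 °C) should then give the (Z)-2-methylbut-2-enoate, which is target 17.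

**Further compounds**

F1 | step 2 | 1-[(2S,3R)-5-bromo-3-hydroxy-2,3-dihydro-1-benzofuran-2-yl]ethenyl trifluoromethanesulfonate (enantiomer of 8) | C=C(OS(=O)(=O)C(F)(F)F)[C@H]1Oc2ccc(Br)cc2[C@H]1O
F2 | step 4 | {[(2S,3S)-5-bromo-2-(prop-1-en-2-yl)-2,3-dihydro-1-benzofuran-3-yl]oxy}(tert-butyl)dimethylsilane | CC(=C)[C@@H]1Oc2ccc(Br)cc2[C@@H]1O[Si](C)(C)C(C)(C)C
F3 | step 4 | (2S,3S)-5-bromo-2-(prop-1-en-2-yl)-2,3-dihydro-1-benzofuran-3-ol | CC(=C)[C@@H]1Oc2ccc(Br)cc2[C@@H]1O
F4 | step 4 | (2S,3S)-5-bromo-2-(prop-1-en-2-yl)-2,3-dihydro-1-benzofuran-3-yl acetate | CC(=C)[C@@H]1Oc2ccc(Br)cc2[C@@H]1OC(C)=O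
F5 | step 4 | (2S,3S)-5-bromo-2-(3-oxoprop-1-en-2-yl)-2,3-dihydro-1-benzofuran-3-yl acetate | C=C(C=O)[C@@H]1Oc2ccc(Br)cc2[C@@H]1OC(C)=O
F6 | step 4 | 2-[(2S,3S)-3-acetoxy-5-bromo-2,3-dihydro-1-benzofuran-2-yl]prop-2-enoic acid | C=C(C(=O)O)[C@@H]1Oc2ccc(Br)cc2[C@@H]1OC(C)=O
F7 | step 10 | methyl 2-[(2S,3S)-3-acetoxy-5-{(1S)-1-[2-(bis(2,2,2-trifluoroethoxy)phosphoryl)propanoyloxy]ethyl}-2,3-dihydro-1-benzofuran-2-yl]prop-2-enoate (both epimers at the phosphonate carbon) | C=C(C(=O)OC)[C@@H]1Oc2ccc([C@H](C)OC(=O)C(C)P(=O)(OCC(F)(F)F)OCC(F)(F)F)cc2[C@@H]1OC(C)=O
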